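## Structural features

The target is built on one carbocycle, ring A, a cyclohex-3-ene numbered C1 to C6. C1 carries the chain C7(=O)–C8H=C9(OH)–C10H=C11H–aryl, a Z-enolised, hydrogen-bonded 1,3-diketone ending in an (E)-styryl unit with a free 4-hydroxy-3-methoxyphenyl group. C2 carries Ar1 (3,4-dimethoxyphenyl) and C6 carries Ar2 (4-hydroxy-3-methoxyphenyl), so the stereocentres C2–C1–C6 are contiguous and all S, with the acyl group trans to Ar1 and cis to Ar2. With the alkene at C3=C4 this is neither the pattern of a simple [4+2] adduct of an (E)-enone nor the all-equatorial arrangement, so it has to be set under kinetic control and then protected. The fragile points are: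
- C1–H, α to a carbonyl (inversion would swap the two relative configurations);
- C2–H, benzylic and allylic, so that C3=C4 can slide into conjugation with Ar1;
- the enolised diketone (retro-Claisen cleavage, oxidation at C8);
- the styryl enone (no hydrogenation possible) and two oxidisable phenols.

The real difficulty is absolute and relative control of the C2–C1–C6 triad next to an epimerisable carbonyl. The key step exploits the fact that the only alkene of ring A, C3=C4, is an unsubstituted cis CH=CH lying one bond from C2 and, through C5, two bonds from C6. Ring A can therefore be closed last from a vinyl group on C2 and an allyl group on C6 without touching a stereocentre.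

## Logic of the disconnections

21 ⇒ 20. The two phenolic O–Si bonds are cut. Free guaiacol units would interfere with the amide base, the hypervalent iodine oxidant and the ruthenium carbene, and both silyl ethers fall in one fluoride treatment. The forward step must be non-basic enough to leave C1 and the diketone alone.

20 ⇒ 19 ⇒ 15 + 17. After lowering C7 to the carbinol level, the C7–C8 bond is cut. This separates the chiral half 15 from the achiral styryl methyl ketone 17, which is one step from 16. The aldol addition must outrun proton transfer from C1, and the oxidation must stop at the diketone.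

15 ⇒ 14. The C3=C4 bond is cut, the only bond of ring A that is remote from all three stereocentres. The ring becomes an acyclic octa-1,7-diene whose stereotriad can be set by acyclic catalyst control. The forward ring closure must beat oligomerisation and must not move the alkene or invert C1.

14 ⇒ 11 + 13. The C1–C2 bond is cut, which removes two stereocentres at once and leaves a β-stereogenic aldehyde and a racemic aryl vinyl carbinol. The forward step must create C1 and C2 under catalyst control, independent of C6, and leave an α-branched aldehyde that does not epimerise.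

11 ⇒ 10 ⇒ 8 ⇒ 7. These are functional group changes: the terminal C=CH2 bond at C4 is cut (methylenation of a masked aldehyde) and C7 is traced back to a CH2–O carbon. The lactone carbonyl carbon of 7 becomes C4 and its O–CH2 carbon becomes C7. The gain is a cyclic acceptor suited to asymmetric conjugate addition; the C6 centre is never α to a carbonyl on this path.

7 ⇒ 5 + 6. The C6–Ar2 bond is cut. This reduces the first stereocentre to a face-selective aryl transfer onto a commercial unsaturated lactone; the demand is high enantioface selection and survival of the aryl silyl ether in aqueous medium.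

5 ⇒ 2 ⇒ 1, 13 ⇒ 12, 17 ⇒ 16. The C–B and O–Si bonds of 5, the carbinol–vinyl bond of 13 and the O–Si bond of 17 are cut, each to a commercial compound by one routine operation.

## Other disconnections considered

Alternative 1: The cut is C1–C2, with O–C4 reconnected, which traces ring A to the δ-lactone A1 (C7 as lactone carbonyl, Ar2 on C6, a 2-arylethenyl group on the carbinol carbon C4). Forward, LiN(iPr)2 and Me3SiCl give the cyclic silyl ketene acetal, which on warming rearranges [3,3] to the silyl ester A2.
- In favour: one metal-free, intramolecular step forms a ring bond, closes ring A, places the alkene at C3=C4 and sets C1 and C2 together by chirality transfer. On this point it is the better plan, since the metathesis sets no stereocentre. C7 also arrives at the acid level.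
- Against: the endocyclic ketene acetal enforces a boat array. Tracing the substituents through it, the 1,2-trans/1,6-cis triad requires the (Z)-styryl group and the 4,6-trans lactone, as drawn for A1. Both are the less accessible isomers, and Ar1 is pushed under the C5–C6 tether in the transition state.
- Comparison: both plans reach the same ring A carbonyl skeleton. Here C1 and C2 are locked to one alkene geometry and one carbinol centre, whereas the chosen plan sets them with two independently exchangeable catalysts. The step count to A1 should be about equal to that to 14.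

Alternative 2: The cuts are C1–C6 and C2–C3. Forward, the silyl diene A3 and the cinnamoyl imide A4 combine under Cu(SbF6)2 with 2,2'-(propane-2,2-diyl)bis(4-tert-butyl-4,5-dihydrooxazole) (divalent copper, chelated by the imide) in an endo [4+2] cycloaddition to give A5.
- In favour: it is the most convergent plan. Two ring bonds and all three permanent stereocentres form in one step, and the endo mode of an (E)-dienophile gives the 1,2-trans/1,6-cis pattern directly. In convergence and stereocentres per step it is better than the chosen plan.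
- Against: a β-aryl acryloyl imide with a donor-substituted ring is a weak dienophile towards an acyclic 1,4-disubstituted diene. The alkene is formed at C4=C5, so a separate acid-mediated protodesilylation with allylic transposition must move it to C3=C4 in the presence of two electron-rich arenes, an aryl silyl ether and the epimerisable C1. The imide must then be exchanged.
- Comparison: the cycloaddition is stereochemically tighter than an acyclic allylation. The chosen plan forms the alkene where it belongs and uses only reactions with close analogy. The step count would be lower for Alternative 2 if the cycloaddition proceeds.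

Alternative 3: The cuts are C6–Ar2 and C1–C7 on an intact ring. Forward, a chiral bisphosphine complex of zerovalent palladium (from Pd2(dba)3) adds the aryl iodide A7 across one of the two enantiotopic alkenes of the Birch-derived diene A6, anti to Ar1. CO insertion and methanolysis then give the ester A8.
- In favour: ring A and its alkene come from an arene, an achiral diene is turned into the full triad in one step, and C7 arrives as an ester. In step economy it is clearly better than the chosen plan.
- Against: the alkylpalladium at C1 lies syn to the hydrogen on C2, so β-hydride elimination to a conjugated diene should compete with CO insertion. CO can also insert into the aryl–palladium bond before the alkene does. The regiochemistry of aryl transfer (C6 against C1) is only weakly biased. An enantioselective three-component reaction of this kind on an unactivated internal alkene lacks close analogy.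
- Comparison: the chosen plan is much longer, but each of its steps rests on an established reaction class, and its stereocentres are set one or two at a time by well-understood catalysts.

Key step: step 9

Remarks before the steps:
- The precursor of the key step is carried as the triisopropylsilyl ether of the Ar2 phenol (same skeleton). This aryl silyl ether must survive n-BuLi, aqueous rhodium catalysis, an ylide/alkoxide medium and a lithium aldolate. 1,4-Benzoquinone is added to the metathesis against alkene migration.
- Assumption: the catalyst enantiomers in steps 3 and 8 are assigned from the usual models of these catalysts, not from a reported case of this substrate. Each catalyst governs one centre only, so a wrong sense would be corrected by taking the antipode without changing the route.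
- Compounds 20 and 21 are drawn as the chelated Z-enol on the styryl side; the other enol tautomer is in rapid equilibrium with it.

## Steps

Step 1
Reactants: 1 4-bromo-2-methoxyphenol
Product: 2 (4-bromo-2-methoxyphenoxy)triisopropylsilane
Conditions: iPr3SiCl (1.1 equiv), imidazole (2.2 equiv), DMF, rt
Reagents that add atoms: chlorotriisopropylsilane, CC(C)[Si](Cl)(C(C)C)C(C)C
Why: Imidazole-promoted O-silylation of a phenol; the bulky silyl group is chosen because its aryl ethers resist organolithium reagents, alkoxides and warm aqueous media far better than the tert-butyldimethylsilyl ether.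

Step 2
Reactants: 2 (4-bromo-2-methoxyphenoxy)triisopropylsilane
Product: 5 {3-methoxy-4-[(triisopropylsilyl)oxy]phenyl}boronic acid, via aryllithium 3 (not isolated), via lithium aryl(triisopropoxy)borate 4 (not isolated)
Conditions: n-BuLi (1.05 equiv), THF, −78 °C; B(OiPr)3 (1.5 equiv), −78 °C to rt; 1 M HCl to pH 5, 0 °C
Reagents that add atoms: triisopropyl borate, CC(C)OB(OC(C)C)OC(C)C; water, O
Why: Bromine–lithium exchange is faster than attack at the hindered silicon, and the lithium para to the silyloxy group cannot undergo silyl migration; trapping with the borate and mild hydrolysis is the standard route to arylboronic acids.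

Step 3
Reactants: 5 {3-methoxy-4-[(triisopropylsilyl)oxy]phenyl}boronic acid (2.5 equiv); 6 5,6-dihydro-2H-pyran-2-one
Product: 7 (4R)-4-{3-methoxy-4-[(triisopropylsilyl)oxy]phenyl}oxan-2-one
Conditions: Rh(acac)(C2H4)2 (3 mol %), (R)-2,2'-bis(diphenylphosphino)-1,1'-binaphthyl (3.3 mol %), 1,4-dioxane/H2O 10:1, 40 °C
Reagents that add atoms: none
Why: Hayashi–Miyaura reaction: transmetalation gives an aryl–rhodium species (monovalent rhodium), the lactone alkene inserts with enantioface selection and water protonates the oxa-allyl intermediate. The (R) ligand is expected to give the (R) lactone, by analogy with the (S) ligand giving (S) adducts of cyclic enones and unsaturated lactones; this sets C6.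

Step 4
Reactants: 7 (4R)-4-{3-methoxy-4-[(triisopropylsilyl)oxy]phenyl}oxan-2-one
Product: 8 (4R)-4-{3-methoxy-4-[(triisopropylsilyl)oxy]phenyl}oxan-2-ol (anomer mixture; used crude)
Conditions: iBu2AlH (1.1 equiv), CH2Cl2, −78 °C; aqueous KNaC4H4O6
Reagents that add atoms: none
Why: Partial reduction of a δ-lactone to the lactol; the tetrahedral aluminium alkoxide is stable at −78 °C, which prevents a second hydride transfer.

Step 5
Reactants: 8 (4R)-4-{3-methoxy-4-[(triisopropylsilyl)oxy]phenyl}oxan-2-ol
Product: 10 (3S)-3-{3-methoxy-4-[(triisopropylsilyl)oxy]phenyl}hex-5-en-1-ol, via open-chain hydroxy aldehyde 9 (not isolated)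
Conditions: Ph3PCH3Br (3.0 equiv), KOtBu (2.9 equiv), THF, 0 °C; then 8, 0 °C to rt
Reagents that add atoms: methyltriphenylphosphonium bromide, C[P+](c1ccccc1)(c1ccccc1)c1ccccc1.[Br-]
Why: Wittig methylenation of the aldehyde in equilibrium with the lactol; the stereocentre is not α to the carbonyl and the hindered aryl silyl ether should tolerate the alkoxide and the ylide.

Step 6
Reactants: 10 (3S)-3-{3-methoxy-4-[(triisopropylsilyl)oxy]phenyl}hex-5-en-1-ol
Product: 11 (3S)-3-{3-methoxy-4-[(triisopropylsilyl)oxy]phenyl}hex-5-enal
Conditions: Dess–Martin periodinane (1.2 equiv), CH2Cl2, 0 °C to rt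
Reagents that add atoms: none
Why: Dess–Martin oxidation of a primary alcohol under near-neutral conditions; the terminal alkene and the β-stereocentre are not affected.

Step 7
Reactants: 12 3,4-dimethoxybenzaldehyde
Product: 13 rac-1-(3,4-dimethoxyphenyl)prop-2-en-1-ol
Conditions: CH2=CHMgBr (1.2 equiv), THF, 0 °C; aqueous NH4Cl
Reagents that add atoms: vinylmagnesium bromide, C=C[Mg]Br
Why: Grignard 1,2-addition to an aromatic aldehyde; the racemate suffices because the carbinol centre is erased on ionisation in step 8.

Step 8
Reactants: 11 (3S)-3-{3-methoxy-4-[(triisopropylsilyl)oxy]phenyl}hex-5-enal (1.0 equiv); 13 rac-1-(3,4-dimethoxyphenyl)prop-2-en-1-ol (1.5 equiv)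
Product: 14 (2S,3S)-2-[(1S)-1-(3,4-dimethoxyphenyl)prop-2-en-1-yl]-3-{3-methoxy-4-[(triisopropylsilyl)oxy]phenyl}hex-5-enal
Conditions: [Ir(cod)Cl]2 (3 mol %), (R)-5-(dinaphtho[2,1-d:1',2'-f][1,3,2]dioxaphosphepin-4-yl)-5H-dibenzo[b,f]azepine (12 mol %), (R)-2-{bis[3,5-bis(trifluoromethyl)phenyl][(trimethylsilyl)oxy]methyl}pyrrolidine (15 mol %), (MeO)2P(O)OH (substoichiometric promoter), ClCH2CH2Cl, 25 °C
Reagents that add atoms: none
Why: Stereodivergent dual-catalytic α-allylation of a linear aldehyde: the acid promoter lets the phosphoramidite–olefin complex of monovalent iridium ionise 13 to an allyl–iridium electrophile (trivalent iridium), which the enamine of 11 attacks at its aryl-bearing terminus. The ligand enantiomer fixes C2 and the amine, by shielding one enamine face, fixes C1, so the anti (1S,2S) pair should form under catalyst control irrespective of C6. The α-branched product forms an enamine only slowly, which protects C1 from epimerisation and from a second allylation.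

Step 9
Reactants: 14 (2S,3S)-2-[(1S)-1-(3,4-dimethoxyphenyl)prop-2-en-1-yl]-3-{3-methoxy-4-[(triisopropylsilyl)oxy]phenyl}hex-5-enal
Product: 15 (1S,2S,6S)-2-(3,4-dimethoxyphenyl)-6-{3-methoxy-4-[(triisopropylsilyl)oxy]phenyl}cyclohex-3-ene-1-carbaldehyde
Conditions: RuCl2(H2IMes)(PCy3)(=CHPh) (second-generation Grubbs catalyst, 5 mol %), 1,4-benzoquinone (10 mol %), CH2Cl2 (0.005 M), 40 °C
Reagents that add atoms: none
Why: Phosphine loss from the ruthenium benzylidene gives the 14-electron carbene, which exchanges by [2+2] cycloaddition and cycloreversion with the unhindered allyl terminus and so places the carbene on C4. This carbene adds intramolecularly to the C2 vinyl group, and collapse of the ruthenacyclobutane forms C3=C4 and a ruthenium methylidene that carries the cycle and leaves as ethene. The closest known reaction type is ring-closing metathesis of octa-1,7-dienes to cyclohexenes, including dienes with an aryl-bearing allylic carbon and a free α-branched aldehyde. Ring A closes as a six-membered carbocycle by joining the two alkene carbons C3 and C4, and the ring size allows only the cis alkene. No stereocentre is created; C1, C2 and C6 are spectators because no bond to them is made or broken. The step needs cyclisation over intermolecular metathesis, which the 1,7 spacing, high dilution and ethene loss secure, the branched C2 vinyl group being a poor partner for dimerisation. It also needs the alkene to stay at C3=C4 and C1 to keep its configuration: the neutral catalyst does not enolise the aldehyde, and 1,4-benzoquinone intercepts ruthenium hydrides that could move the alkene into conjugation with Ar1.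

Step 10
Reactants: 16 dehydrozingerone, (E)-4-(4-hydroxy-3-methoxyphenyl)but-3-en-2-one
Product: 17 (E)-4-{4-[tert-butyl(dimethyl)silyloxy]-3-methoxyphenyl}but-3-en-2-one
Conditions: tBuMe2SiCl (1.2 equiv), imidazole (2.4 equiv), DMF, rt
Reagents that add atoms: tert-butylchlorodimethylsilane, CC(C)(C)[Si](C)(C)Cl
Why: Imidazole-promoted silylation of the phenol; this ether only has to survive the amide base at −78 °C and a neutral oxidation, so the smaller silyl group is sufficient.

Step 11
Reactants: 17 (E)-4-{4-[tert-butyl(dimethyl)silyloxy]-3-methoxyphenyl}but-3-en-2-one (1.2 equiv); 15 (1S,2S,6S)-2-(3,4-dimethoxyphenyl)-6-{3-methoxy-4-[(triisopropylsilyl)oxy]phenyl}cyclohex-3-ene-1-carbaldehyde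
Product: 19 (E)-1-{4-[tert-butyl(dimethyl)silyloxy]-3-methoxyphenyl}-5-[(1S,2S,6S)-2-(3,4-dimethoxyphenyl)-6-{3-methoxy-4-[(triisopropylsilyl)oxy]phenyl}cyclohex-3-en-1-yl]-5-hydroxypent-1-en-3-one as both carbinol epimers, via lithium dienolate 18 (not isolated)
Conditions: LiN(iPr)2 (1.15 equiv), THF, −78 °C, 30 min; then 15, −78 °C; AcOH in THF at −78 °C
Reagents that add atoms: none
Why: Aldol addition: the methyl group is the only enolisable position of 17, so kinetic deprotonation gives the cross-conjugated lithium dienolate, and its addition to the aldehyde at −78 °C is faster than proton abstraction at C1. The new carbinol centre is of no consequence because it is oxidised in the next step.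

Step 12
Reactants: 19 (E)-1-{4-[tert-butyl(dimethyl)silyloxy]-3-methoxyphenyl}-5-[(1S,2S,6S)-2-(3,4-dimethoxyphenyl)-6-{3-methoxy-4-[(triisopropylsilyl)oxy]phenyl}cyclohex-3-en-1-yl]-5-hydroxypent-1-en-3-one
Product: 20 (2Z,4E)-5-{4-[tert-butyl(dimethyl)silyloxy]-3-methoxyphenyl}-1-[(1S,2S,6S)-2-(3,4-dimethoxyphenyl)-6-{3-methoxy-4-[(triisopropylsilyl)oxy]phenyl}cyclohex-3-en-1-yl]-3-hydroxypenta-2,4-dien-1-one
Conditions: 2-iodoxybenzoic acid (3 equiv), EtOAc, 75 °C
Reagents that add atoms: none
Why: Oxidation of a β-hydroxy ketone to the β-diketone with 2-iodoxybenzoic acid, a neutral heterogeneous oxidant that does not attack the central carbon of the product; both phenols are silylated and therefore safe, and the product settles as the chelated enol.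

Step 13
Reactants: 20 (2Z,4E)-5-{4-[tert-butyl(dimethyl)silyloxy]-3-methoxyphenyl}-1-[(1S,2S,6S)-2-(3,4-dimethoxyphenyl)-6-{3-methoxy-4-[(triisopropylsilyl)oxy]phenyl}cyclohex-3-en-1-yl]-3-hydroxypenta-2,4-dien-1-one
Product: 21 (2Z,4E)-1-[(1S,2S,6S)-2-(3,4-dimethoxyphenyl)-6-(4-hydroxy-3-methoxyphenyl)cyclohex-3-en-1-yl]-3-hydroxy-5-(4-hydroxy-3-methoxyphenyl)penta-2,4-dien-1-one (target)
Conditions: Bu4NF (2.5 equiv), AcOH (2.5 equiv), THF, 0 °C
Reagents that add atoms: none
Why: Fluoride cleavage of both aryl silyl ethers; acetic acid buffers the phenoxide and enolate basicity, so C1 should not epimerise and the diketone should not be cleaved.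

## Compound list

1 | 4-bromo-2-methoxyphenol | COc1cc(Br)ccc1O | starting material
2 | (4-bromo-2-methoxyphenoxy)triisopropylsilane | COc1cc(Br)ccc1O[Si](C(C)C)(C(C)C)C(C)C | intermediate
3 | {3-methoxy-4-[(triisopropylsilyl)oxy]phenyl}lithium | COc1cc([Li])ccc1O[Si](C(C)C)(C(C)C)C(C)C | intermediate (not isolated)
4 | lithium {3-methoxy-4-[(triisopropylsilyl)oxy]phenyl}tri(propan-2-yloxy)borate | [Li+].COc1cc([B-](OC(C)C)(OC(C)C)OC(C)C)ccc1O[Si](C(C)C)(C(C)C)C(C)C | intermediate (not isolated)
5 | {3-methoxy-4-[(triisopropylsilyl)oxy]phenyl}boronic acid | COc1cc(B(O)O)ccc1O[Si](C(C)C)(C(C)C)C(C)C | intermediate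
6 | 5,6-dihydro-2H-pyran-2-one | O=C1C=CCCO1 | starting material
7 | (4R)-4-{3-methoxy-4-[(triisopropylsilyl)oxy]phenyl}oxan-2-one | O=C1C[C@H](c2ccc(O[Si](C(C)C)(C(C)C)C(C)C)c(OC)c2)CCO1 | intermediate
8 | (4R)-4-{3-methoxy-4-[(triisopropylsilyl)oxy]phenyl}oxan-2-ol, anomer mixture | OC1C[C@H](c2ccc(O[Si](C(C)C)(C(C)C)C(C)C)c(OC)c2)CCO1 | intermediate
9 | (3R)-5-hydroxy-3-{3-methoxy-4-[(triisopropylsilyl)oxy]phenyl}pentanal | O=CC[C@H](c1ccc(O[Si](C(C)C)(C(C)C)C(C)C)c(OC)c1)CCO | intermediate (not isolated)
10 | (3S)-3-{3-methoxy-4-[(triisopropylsilyl)oxy]phenyl}hex-5-en-1-ol | C=CC[C@H](c1ccc(O[Si](C(C)C)(C(C)C)C(C)C)c(OC)c1)CCO | intermediate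
11 | (3S)-3-{3-methoxy-4-[(triisopropylsilyl)oxy]phenyl}hex-5-enal | C=CC[C@H](c1ccc(O[Si](C(C)C)(C(C)C)C(C)C)c(OC)c1)CC=O | intermediate
12 | 3,4-dimethoxybenzaldehyde | COc1ccc(C=O)cc1OC | starting material
13 | rac-1-(3,4-dimethoxyphenyl)prop-2-en-1-ol | C=CC(O)c1ccc(OC)c(OC)c1 | intermediate
14 | (2S,3S)-2-[(1S)-1-(3,4-dimethoxyphenyl)prop-2-en-1-yl]-3-{3-methoxy-4-[(triisopropylsilyl)oxy]phenyl}hex-5-enal | O=C[C@H]([C@@H](c1ccc(OC)c(OC)c1)C=C)[C@@H](c2ccc(O[Si](C(C)C)(C(C)C)C(C)C)c(OC)c2)CC=C | intermediate (precursor of the key step)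
15 | (1S,2S,6S)-2-(3,4-dimethoxyphenyl)-6-{3-methoxy-4-[(triisopropylsilyl)oxy]phenyl}cyclohex-3-ene-1-carbaldehyde | O=C[C@@H]1[C@@H](c2ccc(OC)c(OC)c2)C=CC[C@@H]1c3ccc(O[Si](C(C)C)(C(C)C)C(C)C)c(OC)c3 | intermediate (product of the key step)
16 | dehydrozingerone, (E)-4-(4-hydroxy-3-methoxyphenyl)but-3-en-2-one | COc1cc(/C=C/C(C)=O)ccc1O | starting material
17 | (E)-4-{4-[tert-butyl(dimethyl)silyloxy]-3-methoxyphenyl}but-3-en-2-one | COc1cc(/C=C/C(C)=O)ccc1O[Si](C)(C)C(C)(C)C | intermediate
18 | lithium (E)-4-{4-[tert-butyl(dimethyl)silyloxy]-3-methoxyphenyl}buta-1,3-dien-2-olate | COc1cc(/C=C/C(=C)O[Li])ccc1O[Si](C)(C)C(C)(C)C | intermediate (not isolated)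
19 | (E)-1-{4-[tert-butyl(dimethyl)silyloxy]-3-methoxyphenyl}-5-[(1S,2S,6S)-2-(3,4-dimethoxyphenyl)-6-{3-methoxy-4-[(triisopropylsilyl)oxy]phenyl}cyclohex-3-en-1-yl]-5-hydroxypent-1-en-3-one, both carbinol epimers | COc1cc(/C=C/C(=O)CC(O)[C@@H]2[C@@H](c3ccc(OC)c(OC)c3)C=CC[C@@H]2c4ccc(O[Si](C(C)C)(C(C)C)C(C)C)c(OC)c4)ccc1O[Si](C)(C)C(C)(C)C | intermediate
20 | (2Z,4E)-5-{4-[tert-butyl(dimethyl)silyloxy]-3-methoxyphenyl}-1-[(1S,2S,6S)-2-(3,4-dimethoxyphenyl)-6-{3-methoxy-4-[(triisopropylsilyl)oxy]phenyl}cyclohex-3-en-1-yl]-3-hydroxypenta-2,4-dien-1-one | COc1cc(/C=C/C(O)=C/C(=O)[C@@H]2[C@@H](c3ccc(OC)c(OC)c3)C=CC[C@@H]2c4ccc(O[Si](C(C)C)(C(C)C)C(C)C)c(OC)c4)ccc1O[Si](C)(C)C(C)(C)C | intermediate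
21 | (2Z,4E)-1-[(1S,2S,6S)-2-(3,4-dimethoxyphenyl)-6-(4-hydroxy-3-methoxyphenyl)cyclohex-3-en-1-yl]-3-hydroxy-5-(4-hydroxy-3-methoxyphenyl)penta-2,4-dien-1-one | COc1cc(/C=C/C(O)=C/C(=O)[C@@H]2[C@@H](c3ccc(OC)c(OC)c3)C=CC[C@@H]2c2ccc(O)c(OC)c2)ccc1O | target

Total step count: 13. Longest linear sequence: 11 steps (1, 2, 3, 4, 5, 6, 8, 9, 11, 12, 13); steps 7 and 10 are one-step side branches.

## Least certain steps

Step 8. Catalyst control may be incomplete on a β-branched, β-stereogenic aldehyde: enamine formation is slower than with unbranched aldehydes, and the resident C6 centre may oppose the amine in the mismatched sense. The electron-rich carbinol can also be diverted into ether formation or arene alkylation once ionised, and the assumed sense of induction of either catalyst may be the reverse of what is needed. The fallback replaces the intermolecular allylation by a sigmatropic shift. It sets out from 11 and comes back at 14: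
- Pinnick oxidation (NaClO2, NaH2PO4, 2-methylbut-2-ene) should give (3S)-3-{3-methoxy-4-[(triisopropylsilyl)oxy]phenyl}hex-5-enoic acid F1.
- Carbodiimide esterification (N,N'-dicyclohexylcarbodiimide, 4-dimethylaminopyridine) with commercial (E)-3-(3,4-dimethoxyphenyl)prop-2-en-1-ol should give the allyl ester F2.
- Ireland–Claisen rearrangement (LiN(iPr)2, Me3SiCl, THF, −78 °C, then 60 °C) would pass through the silyl ketene acetal F3, with the chain trans to the silyloxy group, and the silyl ester F4, and give the acid F5 after hydrolysis. The chair array with the (E)-alkene gives the required C1/C2 anti relation. The face is chosen only by the C6 centre, so the epimer pair at C1/C2 may have to be separated.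
- Coupling with MeNH(OMe)·HCl gives the Weinreb amide F6, and iBu2AlH at −78 °C returns 14.

Step 9 (key step). Ring closure may be slowed by chelation of the aldehyde oxygen to the ruthenium carbene, and during a long reaction ruthenium hydrides could move the C2 vinyl group or the new ring alkene into conjugation with Ar1, which would erase C2. The fallback removes the carbonyl from the metathesis substrate. It sets out from 14 and comes back at 15: NaBH4 in MeOH at 0 °C reduces 14 to the dienyl alcohol F7; the same ruthenium catalyst closes ring A on F7 to the cyclohexenylmethanol F8; Dess–Martin oxidation returns 15.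

Step 11. The aldehyde is flanked by two aryl-bearing carbons, so addition may be slow enough for proton transfer from C1 (epimerisation) or retro-aldol reversal to compete; the aldol can also cyclise by oxa-Michael addition onto the styryl enone if it is kept. The fallback changes from a basic enolate to Lewis acid activation. It sets out from 17 (with 15) and comes back at 19: Me3SiOTf and Et3N convert 17 into the 2-silyloxydiene F9, and BF3·OEt2-mediated Mukaiyama aldol addition of F9 to 15 at −78 °C gives 19 after aqueous work-up.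

Step 12. Oxidation may go beyond the diketone at the doubly activated C8, or C1 may epimerise during heating of the enolisable product. The fallback avoids the oxidation by forming the C7–C8 bond at the acid oxidation level. It sets out from 15 (with 17) and comes back at 20: Pinnick oxidation gives the ring A acid F10; 1-(methylsulfonyl)benzotriazole and Et3N convert it into the N-acylbenzotriazole F11; soft enolisation of 17 with MgBr2·OEt2 and iPr2NEt in CH2Cl2 and C-acylation by F11 give 20 directly.

## Further compounds

F1 | step 8 | (3S)-3-{3-methoxy-4-[(triisopropylsilyl)oxy]phenyl}hex-5-enoic acid | C=CC[C@H](c1ccc(O[Si](C(C)C)(C(C)C)C(C)C)c(OC)c1)CC(=O)O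
F2 | step 8 | (E)-3-(3,4-dimethoxyphenyl)prop-2-en-1-yl (3S)-3-{3-methoxy-4-[(triisopropylsilyl)oxy]phenyl}hex-5-enoate | C=CC[C@H](c1ccc(O[Si](C(C)C)(C(C)C)C(C)C)c(OC)c1)CC(=O)OC/C=C/c1ccc(OC)c(OC)c1
F3 | step 8 | trimethylsilyl ketene acetal of F2, chain trans to the silyloxy group (not isolated) | C=CC[C@H](c1ccc(O[Si](C(C)C)(C(C)C)C(C)C)c(OC)c1)/C=C(/O[Si](C)(C)C)OC/C=C/c1ccc(OC)c(OC)c1
F4 | step 8 | trimethylsilyl (2S,3S)-2-[(1S)-1-(3,4-dimethoxyphenyl)prop-2-en-1-yl]-3-{3-methoxy-4-[(triisopropylsilyl)oxy]phenyl}hex-5-enoate (not isolated) | C[Si](C)(C)OC(=O)[C@H]([C@@H](c1ccc(OC)c(OC)c1)C=C)[C@@H](c1ccc(O[Si](C(C)C)(C(C)C)C(C)C)c(OC)c1)CC=C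
F5 | step 8 | (2S,3S)-2-[(1S)-1-(3,4-dimethoxyphenyl)prop-2-en-1-yl]-3-{3-methoxy-4-[(triisopropylsilyl)oxy]phenyl}hex-5-enoic acid | OC(=O)[C@H]([C@@H](c1ccc(OC)c(OC)c1)C=C)[C@@H](c1ccc(O[Si](C(C)C)(C(C)C)C(C)C)c(OC)c1)CC=C
F6 | step 8 | (2S,3S)-2-[(1S)-1-(3,4-dimethoxyphenyl)prop-2-en-1-yl]-N-methoxy-N-methyl-3-{3-methoxy-4-[(triisopropylsilyl)oxy]phenyl}hex-5-enamide | CON(C)C(=O)[C@H]([C@@H](c1ccc(OC)c(OC)c1)C=C)[C@@H](c1ccc(O[Si](C(C)C)(C(C)C)C(C)C)c(OC)c1)CC=C
F7 | step 9 | (2S,3S)-2-[(1S)-1-(3,4-dimethoxyphenyl)prop-2-en-1-yl]-3-{3-methoxy-4-[(triisopropylsilyl)oxy]phenyl}hex-5-en-1-ol | OC[C@H]([C@@H](c1ccc(OC)c(OC)c1)C=C)[C@@H](c1ccc(O[Si](C(C)C)(C(C)C)C(C)C)c(OC)c1)CC=C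
F8 | step 9 | [(1S,2S,6S)-2-(3,4-dimethoxyphenyl)-6-{3-methoxy-4-[(triisopropylsilyl)oxy]phenyl}cyclohex-3-en-1-yl]methanol | OC[C@@H]1[C@@H](c2ccc(OC)c(OC)c2)C=CC[C@@H]1c3ccc(O[Si](C(C)C)(C(C)C)C(C)C)c(OC)c3
F9 | step 11 | tert-butyl{2-methoxy-4-[(E)-3-(trimethylsilyloxy)buta-1,3-dien-1-yl]phenoxy}dimethylsilane | COc1cc(/C=C/C(=C)O[Si](C)(C)C)ccc1O[Si](C)(C)C(C)(C)C
F10 | step 12 | (1S,2S,6S)-2-(3,4-dimethoxyphenyl)-6-{3-methoxy-4-[(triisopropylsilyl)oxy]phenyl}cyclohex-3-ene-1-carboxylic acid | OC(=O)[C@@H]1[C@@H](c2ccc(OC)c(OC)c2)C=CC[C@@H]1c3ccc(O[Si](C(C)C)(C(C)C)C(C)C)c(OC)c3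
F11 | step 12 | 1-[(1S,2S,6S)-2-(3,4-dimethoxyphenyl)-6-{3-methoxy-4-[(triisopropylsilyl)oxy]phenyl}cyclohex-3-ene-1-carbonyl]-1H-benzotriazole | O=C([C@@H]1[C@@H](c2ccc(OC)c(OC)c2)C=CC[C@@H]1c3ccc(O[Si](C(C)C)(C(C)C)C(C)C)c(OC)c3)n4nnc5ccccc54
A1 | alternative 1 | (4S,6R)-4-{4-[tert-butyl(dimethyl)silyloxy]-3-methoxyphenyl}-6-[(Z)-2-(3,4-dimethoxyphenyl)ethenyl]oxan-2-one (4,6-trans) | O=C1C[C@@H](c2ccc(O[Si](C)(C)C(C)(C)C)c(OC)c2)C[C@H](/C=C\c3ccc(OC)c(OC)c3)O1
A2 | alternative 1 | trimethylsilyl (1S,2S,6S)-6-{4-[tert-butyl(dimethyl)silyloxy]-3-methoxyphenyl}-2-(3,4-dimethoxyphenyl)cyclohex-3-ene-1-carboxylate | C[Si](C)(C)OC(=O)[C@@H]1[C@@H](c2ccc(OC)c(OC)c2)C=CC[C@@H]1c3ccc(O[Si](C)(C)C(C)(C)C)c(OC)c3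
A3 | alternative 2 | tert-butyl{2-methoxy-4-[(1E,3E)-4-(trimethylsilyl)buta-1,3-dien-1-yl]phenoxy}dimethylsilane | C[Si](C)(C)/C=C/C=C/c1ccc(O[Si](C)(C)C(C)(C)C)c(OC)c1
A4 | alternative 2 | 3-[(E)-3-(3,4-dimethoxyphenyl)prop-2-enoyl]-1,3-oxazolidin-2-one | O=C(/C=C/c1ccc(OC)c(OC)c1)N1CCOC1=O
A5 | alternative 2 | endo cycloadduct, 3-[(1S,2S,6S)-ring A carbonyl]-1,3-oxazolidin-2-one with trimethylsilyl on C3 (cis to the acyl group and Ar2) and the alkene at C4=C5 | O=C(N1CCOC1=O)[C@@H]2[C@@H](c3ccc(OC)c(OC)c3)[C@H]([Si](C)(C)C)C=C[C@@H]2c4ccc(O[Si](C)(C)C(C)(C)C)c(OC)c4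
A6 | alternative 3 | 4-(cyclohexa-2,5-dien-1-yl)-1,2-dimethoxybenzene | COc1ccc(C2C=CCC=C2)cc1OC
A7 | alternative 3 | tert-butyl(4-iodo-2-methoxyphenoxy)dimethylsilane | COc1cc(I)ccc1O[Si](C)(C)C(C)(C)C
A8 | alternative 3 | methyl (1S,2S,6S)-6-{4-[tert-butyl(dimethyl)silyloxy]-3-methoxyphenyl}-2-(3,4-dimethoxyphenyl)cyclohex-3-ene-1-carboxylate | COC(=O)[C@@H]1[C@@H](c2ccc(OC)c(OC)c2)C=CC[C@@H]1c3ccc(O[Si](C)(C)C(C)(C)C)c(OC)c3
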